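The solid substrate feeds a solution in which starting material has two fates, and the double product at the end of the run lies on one of them.

    starting material + reagent → single product (k1 = 0.00127 L mol⁻¹ s⁻¹)
    reagent + single product → double product (k2 = 0.00283 L mol⁻¹ s⁻¹)
    reagent + double product → triple product (k3 = 4.02 × 10⁻⁴ L mol⁻¹ s⁻¹)
    solid substrate ⇌ starting material, rate k4*(cs4 - [starting material]) while solid is left; crystals form when [starting material] > cs4 (cs4 = 34 mM, k4 = 0.00491 s⁻¹)
    2 starting material → self-condensation product (k5 = 0.00453 L mol⁻¹ s⁻¹)

solid substrate 0.10 M; reagent 0.120 M; time 4.0 h

- a species is counted by the solid substrate in it: one self-condensation product counts as two
- a step written with two of one species runs at k times the square of its concentration and takes two of it each time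
- given per volume of solution although it is solid: solid substrate
- at the start none of the solid substrate is in solution
- run time (flask): 4.0 h

- the double product standing at 4.0 h, as a percentage of the solid substrate charged
- the change that raises the amount of double product at 4.0 h, in percent of the solid substrate charged most ("none" if none brings more than 2 percentage points) (blue / grey / amber / none)
- amount of double product at 4.0 h, in percent of the solid substrate charged, after amber

- blue: doubling the solubility in step 4, all else as stated
- grey: doubling the dissolution coefficient of step 4, all else as stated
- amber: doubling the amount of reagent, all else as stated

I laid out the clocks from the shortest. The gap to saturation closed with a half-time of 0.0392 h, far shorter than the first half-life of starting material by self-condensation at saturation, 0.902 h, so I took starting material as standing near its solubility, 34 mM, while solid lasted. That concentration entered the fork at two orders: self-condensation ran on its square, and the reagent step, with a half-life of 1.3 h at the charged reagent, on its first power. So I carried the branch ratio S, a selectivity factor: the rate constant of the reagent step times the charged reagent, over twice the self-condensation constant times the solubility, S = 0.495. From it I reckoned a share S/(1+S), or 33.1%, of the solid substrate on the reagent side. The slowest clock was the 4.0 h half-life of double product against triple formation, about the length of the run. I took the reagent side as reaching double product evenly over 4.0 h, which kept a part 0.721 of it, and I reckoned 23.9%.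

In my reckoning doubled solubility took S to 0.247, doubled dissolution left it at 0.495, and doubled reagent took it to 0.990 while the kept part fell to 0.540. With 49.7% on the reagent side I reckoned 26.9% for amber, and my choice was amber.

The forecast held that “Self-condensation takes about twice what the reagent takes”. It gave 21% (from 18.5% to 23.5%), chose amber, and gave 28.5% (from 25% to 32%). My first figure was higher than the forecast's, and my amber figure lower.

The flask gave 21.4%, and 30.2% after amber. The best change was amber, whose 8.8 percentage points was more than the −2 points for blue and the −0.079 points for grey. In the flask, with solid at 0%, the rate ratio that S stands for had reached 1.5 at 4.00 h. In the neighbour flask charged with 0.40 M of solid substrate, 49.3% was still solid at 4.00 h and starting material stood at 31.8 mM. S, reckoned with that flask's standing reagent and starting material, was 0.181, and its single, double and triple products together held 11.0% against 31.8% of self-condensation product.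

The numbers come from no measurement; the rest is arithmetic.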